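**Retrosynthetic overview**
1. The ten-membered carbocycle is closed last, by ring-closing metathesis at C4=C5 of a seco-diene.
2. C2–C3 and the C2 carbinol come from a catalytic asymmetric allylboration of a C2 aldehyde; the C9 carbinol comes from Felkin–Anh reduction of a C9 ketone, so the C8 and C9 esters go on one at a time.
3. The cis C9(=O)–C10(CO2Me)=C1–C2HO unit is an oxidatively opened furan-3-carboxylate, so the enoate geometry is inherited from the heteroaromatic ring.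
4. The α-methylene trans-γ-lactone (first ring formed, C6–C8) comes from Eschenmoser methylenation, Felkin vinylation/lactonisation and a D-proline cross-aldol that sets C7 and C8.
5. Starting materials: methyl furan-3-carboxylate, methyl 4-oxobutanoate, angelic acid and 2-methylidenepropane-1,3-diol.

Assumption: atoms are labelled by germacrane numbering (lactone O on C6, C12 lactone carbonyl, C14 ester carbon, C15 CH2OH); the SMILES is read as 2S,6R,7S,8S,9S, both ring alkenes cis within the ring (CIP E), ester on C8 = (Z)-2-methylbut-2-enoate (angelate).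

**Route**

Step 1
Reactants: 1 methyl furan-3-carboxylate
Product: 3 methyl 2-formylfuran-3-carboxylate, via furylmagnesium chloride 2 (not isolated)
Conditions: TMPMgCl·LiCl (1.1 equiv), THF, −40 °C; DMF, −40 to 23 °C; aq NH4Cl
Reagents that add atoms: N,N-dimethylformamide CN(C)C=O; TMPMgCl·LiCl CC1(C)CCCC(C)(C)N1[Mg]Cl.[Li+].[Cl-] (its MgCl stays only in 2)
Why: Directed magnesiation by the hindered amide base occurs at C2, the position both alpha to the ring oxygen and ortho to the ester, and the furyl Grignard is formylated by DMF (directed metalation–formylation).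

Step 2
Reactants: 3 methyl 2-formylfuran-3-carboxylate; 4 methyl 4-oxobutanoate
Product: 5 methyl (3R,4S)-3-formyl-4-hydroxy-4-[3-(methoxycarbonyl)furan-2-yl]butanoate
Conditions: D-proline (20 mol%), DMF, 4 °C, 4 (2 equiv) added over 24 h; aqueous work-up, crude used at once
Reagents that add atoms: none
Why: In this proline-catalysed direct cross-aldol the (E)-enamine of 4 attacks one face of the non-enolisable, electron-poor aldehyde 3 through the hydrogen-bonded chair transition state to give the anti-aldol, and D-proline gives the (3R,4S) enantiomer that carries C7 and C8 of the target.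

Step 3
Reactants: 5 methyl (3R,4S)-3-formyl-4-hydroxy-4-[3-(methoxycarbonyl)furan-2-yl]butanoate
Product: 8 methyl 2-{(S)-[(2R,3S)-2-ethenyl-5-oxooxolan-3-yl][(triethylsilyl)oxy]methyl}furan-3-carboxylate, via silyl ether aldehyde 6 (not isolated), via hydroxy ester 7 (not isolated)
Conditions: TESCl, imidazole, CH2Cl2, −20 °C; filter, concentrate; CH2=CHMgBr, THF, −78 °C; aq NH4Cl; PPTS (cat.), CH2Cl2, 23 °C
Reagents that add atoms: chlorotriethylsilane CC[Si](Cl)(CC)CC; vinylmagnesium bromide C=C[Mg]Br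
Why: With the aldol hydroxyl masked as a non-chelating silyl ether, the vinyl Grignard adds to the α-branched aldehyde under Felkin–Anh control (anti to the large C8 substituent) to set C6 as R, and the γ-hydroxy ester then closes to the trans-γ-lactone.

Step 4
Reactants: 8 methyl 2-{(S)-[(2R,3S)-2-ethenyl-5-oxooxolan-3-yl][(triethylsilyl)oxy]methyl}furan-3-carboxylate
Product: 12 methyl 2-{(S)-[(2R,3R)-2-ethenyl-4-methylidene-5-oxooxolan-3-yl](hydroxy)methyl}furan-3-carboxylate, via Mannich base 9 (not isolated), via trimethylammonium iodide 10 (not isolated), via silyl ether methylene lactone 11 (not isolated)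
Conditions: LiN(SiMe3)2, THF, −78 °C; Me2N=CH2+ I−, −78 to 0 °C; MeI, MeOH, 23 °C; aq NaHCO3, EtOAc, 23 °C; 1 M HCl, THF, 0 °C
Reagents that add atoms: Eschenmoser's salt C=[N+](C)C.[I-]; iodomethane CI (its methyl stays only in 10)
Why: Mannich reaction of the lactone enolate with Eschenmoser's salt, N-methylation and base-induced elimination install the exocyclic methylene without touching C6–C8, and the acidic finish removes the silyl ether (the C7 descriptor changes only because of CIP priorities).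

Step 5
Reactants: 12 methyl 2-{(S)-[(2R,3R)-2-ethenyl-4-methylidene-5-oxooxolan-3-yl](hydroxy)methyl}furan-3-carboxylate; 13 (2Z)-2-methylbut-2-enoic acid (angelic acid)
Product: 15 methyl 2-{(S)-[(2R,3S)-2-ethenyl-4-methylidene-5-oxooxolan-3-yl]{[(2Z)-2-methylbut-2-enoyl]oxy}methyl}furan-3-carboxylate, via mixed anhydride 14 (not isolated)
Conditions: 13, 2,4,6-Cl3C6H2COCl, Et3N, toluene, 23 °C; then 12, 80 °C (no DMAP)
Reagents that add atoms: 2,4,6-trichlorobenzoyl chloride O=C(Cl)c1c(Cl)cc(Cl)cc1Cl (its aroyl group stays only in 14)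
Why: Yamaguchi esterification through the mixed anhydride acylates the hindered secondary alcohol, and leaving out DMAP suppresses isomerisation of the angelate to the tiglate.

Step 6
Reactants: 15 methyl 2-{(S)-[(2R,3S)-2-ethenyl-4-methylidene-5-oxooxolan-3-yl]{[(2Z)-2-methylbut-2-enoyl]oxy}methyl}furan-3-carboxylate
Product: 16 methyl (2E)-2-[(2S)-2-[(2R,3S)-2-ethenyl-4-methylidene-5-oxooxolan-3-yl]-2-{[(2Z)-2-methylbut-2-enoyl]oxy}acetyl]-4-oxobut-2-enoate (formyl carbon cis to the ketone carbon)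
Conditions: DMDO (1.2 equiv, acetone), CH2Cl2, −40 to 0 °C, dark; concentrate cold, use at once
Reagents that add atoms: dimethyldioxirane CC1(C)OO1
Why: Dimethyldioxirane epoxidises the furan, the most electron-rich π-system present, and the epoxide opens to the cis-2-ene-1,4-dicarbonyl (oxidative furan ring opening), giving the C9 ketone, the C2 aldehyde and the C1=C10 geometry (C9 cis to C2) in one operation.

Step 7
Reactants: 17 2-methylidenepropane-1,3-diol
Product: 18 2-{[(tert-butyldiphenylsilyl)oxy]methyl}prop-2-en-1-ol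
Conditions: NaH (1.0 equiv), THF, 0 to 23 °C; TBDPSCl (1.0 equiv)
Reagents that add atoms: tert-butyl(chloro)diphenylsilane CC(C)(C)[Si](Cl)(c1ccccc1)c1ccccc1
Why: Monosilylation of the symmetrical diol through its sparingly soluble monosodium alkoxide gives the mono-ether selectively.

Step 8
Reactants: 18 2-{[(tert-butyldiphenylsilyl)oxy]methyl}prop-2-en-1-ol
Product: 19 tert-butyldiphenyl({2-[(4,4,5,5-tetramethyl-1,3,2-dioxaborolan-2-yl)methyl]prop-2-en-1-yl}oxy)silane
Conditions: B2pin2, Pd(MeCN)4(BF4)2 (5 mol%), DMSO/MeOH, 50 °C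
Reagents that add atoms: bis(pinacolato)diboron CC1(C)OB(OC1(C)C)B1OC(C)(C)C(C)(C)O1
Why: Palladium-catalysed borylation of the free allylic alcohol replaces OH by Bpin, and the two allyl termini are equivalent so no regiochemical issue arises.

Step 9
Reactants: 16 cis-keto-enal (named in step 6); 19 allylboronate (named in step 8)
Product: 21 methyl (2E,4S)-6-{[(tert-butyldiphenylsilyl)oxy]methyl}-2-[(1S,2S)-2-[(2R,3S)-2-ethenyl-4-methylidene-5-oxooxolan-3-yl]-1-hydroxy-2-{[(2Z)-2-methylbut-2-enoyl]oxy}ethyl]-4-hydroxyhepta-2,6-dienoate, via boronate ester ketone 20 (not isolated)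
Conditions: (S)-TRIP (10 mol%), 4 Å MS, toluene, −40 °C; then MeOH, CeCl3·7H2O, NaBH4, −78 °C; AcOH quench
Reagents that add atoms: none
Why: Proposed new method: a chiral phosphoric acid-catalysed allylboration applied for the first time to a cis-4-oxo-enal and to a 2-(silyloxymethyl)allyl pinacol boronate. The acid hydrogen-bonds to a boronate oxygen and the formyl C–H in a closed chair transition state, so only the aldehyde (not the hindered α-acyloxy ketone) reacts and the (S)-catalyst sets C2 as S while forming C2–C3. The O–Bpin group keeps the new oxygen from cyclising onto the ketone (furan re-formation) until the in situ Luche reduction, which under polar Felkin–Anh control (hydride anti to the C8–O bond) gives the 8,9-syn C9 alcohol. The closest known reaction is the TRIP-catalysed allylboration of simple aldehydes with allyl and 2-methylallyl pinacol boronates.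

Step 10
Reactants: 21 diol (named in step 9)
Product: 22 methyl (2E,4S)-6-{[(tert-butyldiphenylsilyl)oxy]methyl}-2-[(1S,2S)-2-[(2R,3S)-2-ethenyl-4-methylidene-5-oxooxolan-3-yl]-1-hydroxy-2-{[(2Z)-2-methylbut-2-enoyl]oxy}ethyl]-4-[(triethylsilyl)oxy]hepta-2,6-dienoate
Conditions: TESCl (1.05 equiv), imidazole, CH2Cl2, −40 °C
Reagents that add atoms: chlorotriethylsilane CC[Si](Cl)(CC)CC
Why: The C2 hydroxyl (between CH2 and CH=) is silylated much faster than the C9 hydroxyl, which sits between a fully substituted alkene carbon and the acyloxy-bearing C8 (steric differentiation in silyl ether formation).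

Step 11
Reactants: 22 C2 silyl ether (named in step 10)
Product: 23 methyl (2E,4S)-2-[(1S,2S)-1-(acetyloxy)-2-[(2R,3S)-2-ethenyl-4-methylidene-5-oxooxolan-3-yl]-2-{[(2Z)-2-methylbut-2-enoyl]oxy}ethyl]-6-{[(tert-butyldiphenylsilyl)oxy]methyl}-4-[(triethylsilyl)oxy]hepta-2,6-dienoate
Conditions: Ac2O, pyridine, DMAP (10 mol%), CH2Cl2, 0 °C
Reagents that add atoms: acetic anhydride CC(=O)OC(C)=O
Why: DMAP-catalysed acylation of the one remaining free (C9) hydroxyl installs the acetate before any acyl migration from O8 can occur.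

Step 12
Reactants: 23 acetate (named in step 11)
Product: 24 methyl (2E,4S)-2-[(1S,2S)-1-(acetyloxy)-2-[(2R,3S)-2-ethenyl-4-methylidene-5-oxooxolan-3-yl]-2-{[(2Z)-2-methylbut-2-enoyl]oxy}ethyl]-4-hydroxy-6-(hydroxymethyl)hepta-2,6-dienoate
Conditions: HF·pyridine, pyridine, THF, 0 to 23 °C
Reagents that add atoms: none
Why: Buffered fluoride cleaves both silyl ethers while the acetate, angelate, methyl ester and α-methylene lactone survive the mildly acidic medium.

Step 13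
Reactants: 24 seco-diol (named in step 12)
Product: 25 methyl (3aS,4S,5S,6E,8S,10E,11aR)-5-(acetyloxy)-8-hydroxy-10-(hydroxymethyl)-3-methylidene-4-{[(2Z)-2-methylbut-2-enoyl]oxy}-2-oxo-2,3,3a,4,5,8,9,11a-octahydrocyclodeca[b]furan-6-carboxylate (CNP0195669.2)
Conditions: second-generation Hoveyda–Grubbs catalyst RuCl2(SIMes)(=CH-C6H4-2-OiPr) (15 mol%), 1,4-benzoquinone (30 mol%), toluene (1 mM), 80 °C
Reagents that add atoms: none
Why: Ring-closing metathesis joins the vinyl group on C6 with the 1,1-disubstituted alkene (the enoate, angelate and α-methylene lactone are poor partners), and the ten-membered ring forces the new trisubstituted C4=C5 bond to be cis within the ring (C6 cis to C3, CIP E), as in the target.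

**Compound list**
1 | methyl furan-3-carboxylate | COC(=O)c1ccoc1 | starting material
2 | [3-(methoxycarbonyl)furan-2-yl]magnesium chloride, LiCl complex | COC(=O)c1ccoc1[Mg]Cl.[Li+].[Cl-] | intermediate
3 | methyl 2-formylfuran-3-carboxylate | COC(=O)c1ccoc1C=O | intermediate
4 | methyl 4-oxobutanoate | COC(=O)CCC=O | starting material
5 | methyl (3R,4S)-3-formyl-4-hydroxy-4-[3-(methoxycarbonyl)furan-2-yl]butanoate | COC(=O)C[C@@H](C=O)[C@H](O)c1occc1C(=O)OC | intermediate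
6 | methyl (3R,4S)-3-formyl-4-[3-(methoxycarbonyl)furan-2-yl]-4-[(triethylsilyl)oxy]butanoate | COC(=O)C[C@@H](C=O)[C@H](O[Si](CC)(CC)CC)c1occc1C(=O)OC | intermediate
7 | methyl (3S,4R)-4-hydroxy-3-{(S)-[3-(methoxycarbonyl)furan-2-yl][(triethylsilyl)oxy]methyl}hex-5-enoate | COC(=O)C[C@@H]([C@H](O)C=C)[C@H](O[Si](CC)(CC)CC)c1occc1C(=O)OC | intermediate
8 | methyl 2-{(S)-[(2R,3S)-2-ethenyl-5-oxooxolan-3-yl][(triethylsilyl)oxy]methyl}furan-3-carboxylate | C=C[C@H]1OC(=O)C[C@@H]1[C@H](O[Si](CC)(CC)CC)c1occc1C(=O)OC | intermediate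
9 | methyl 2-{(S)-[(2R,3S)-4-[(dimethylamino)methyl]-2-ethenyl-5-oxooxolan-3-yl][(triethylsilyl)oxy]methyl}furan-3-carboxylate (both C4 epimers) | C=C[C@H]1OC(=O)C(CN(C)C)[C@@H]1[C@H](O[Si](CC)(CC)CC)c1occc1C(=O)OC | intermediate
10 | 1-[(4S,5R)-5-ethenyl-4-{(S)-[3-(methoxycarbonyl)furan-2-yl][(triethylsilyl)oxy]methyl}-2-oxooxolan-3-yl]-N,N,N-trimethylmethanaminium iodide (both C3 epimers) | C=C[C@H]1OC(=O)C(C[N+](C)(C)C)[C@@H]1[C@H](O[Si](CC)(CC)CC)c1occc1C(=O)OC.[I-] | intermediate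
11 | methyl 2-{(S)-[(2R,3S)-2-ethenyl-4-methylidene-5-oxooxolan-3-yl][(triethylsilyl)oxy]methyl}furan-3-carboxylate | C=C[C@H]1OC(=O)C(=C)[C@@H]1[C@H](O[Si](CC)(CC)CC)c1occc1C(=O)OC | intermediate
12 | methyl 2-{(S)-[(2R,3R)-2-ethenyl-4-methylidene-5-oxooxolan-3-yl](hydroxy)methyl}furan-3-carboxylate | C=C[C@H]1OC(=O)C(=C)[C@@H]1[C@H](O)c1occc1C(=O)OC | intermediate
13 | (2Z)-2-methylbut-2-enoic acid (angelic acid) | C/C=C(/C)C(=O)O | starting material
14 | (2Z)-2-methylbut-2-enoic 2,4,6-trichlorobenzoic anhydride | C/C=C(/C)C(=O)OC(=O)c1c(Cl)cc(Cl)cc1Cl | intermediate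
15 | methyl 2-{(S)-[(2R,3S)-2-ethenyl-4-methylidene-5-oxooxolan-3-yl]{[(2Z)-2-methylbut-2-enoyl]oxy}methyl}furan-3-carboxylate | C=C[C@H]1OC(=O)C(=C)[C@@H]1[C@H](OC(=O)/C(C)=C\C)c1occc1C(=O)OC | intermediate
16 | methyl (2E)-2-[(2S)-2-[(2R,3S)-2-ethenyl-4-methylidene-5-oxooxolan-3-yl]-2-{[(2Z)-2-methylbut-2-enoyl]oxy}acetyl]-4-oxobut-2-enoate | C=C[C@H]1OC(=O)C(=C)[C@@H]1[C@H](OC(=O)/C(C)=C\C)C(=O)/C(C(=O)OC)=C\C=O | intermediate
17 | 2-methylidenepropane-1,3-diol | C=C(CO)CO | starting material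
18 | 2-{[(tert-butyldiphenylsilyl)oxy]methyl}prop-2-en-1-ol | C=C(CO)CO[Si](c1ccccc1)(c1ccccc1)C(C)(C)C | intermediate
19 | tert-butyldiphenyl({2-[(4,4,5,5-tetramethyl-1,3,2-dioxaborolan-2-yl)methyl]prop-2-en-1-yl}oxy)silane | C=C(CO[Si](c1ccccc1)(c1ccccc1)C(C)(C)C)CB1OC(C)(C)C(C)(C)O1 | intermediate
20 | methyl (2E,4S)-6-{[(tert-butyldiphenylsilyl)oxy]methyl}-2-[(2S)-2-[(2R,3S)-2-ethenyl-4-methylidene-5-oxooxolan-3-yl]-2-{[(2Z)-2-methylbut-2-enoyl]oxy}acetyl]-4-[(4,4,5,5-tetramethyl-1,3,2-dioxaborolan-2-yl)oxy]hepta-2,6-dienoate | C=C[C@H]1OC(=O)C(=C)[C@@H]1[C@H](OC(=O)/C(C)=C\C)C(=O)/C(C(=O)OC)=C\[C@@H](OB2OC(C)(C)C(C)(C)O2)CC(=C)CO[Si](c2ccccc2)(c2ccccc2)C(C)(C)C | intermediate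
21 | methyl (2E,4S)-6-{[(tert-butyldiphenylsilyl)oxy]methyl}-2-[(1S,2S)-2-[(2R,3S)-2-ethenyl-4-methylidene-5-oxooxolan-3-yl]-1-hydroxy-2-{[(2Z)-2-methylbut-2-enoyl]oxy}ethyl]-4-hydroxyhepta-2,6-dienoate | C=C[C@H]1OC(=O)C(=C)[C@@H]1[C@H](OC(=O)/C(C)=C\C)[C@@H](O)/C(C(=O)OC)=C\[C@@H](O)CC(=C)CO[Si](c2ccccc2)(c2ccccc2)C(C)(C)C | intermediate
22 | methyl (2E,4S)-6-{[(tert-butyldiphenylsilyl)oxy]methyl}-2-[(1S,2S)-2-[(2R,3S)-2-ethenyl-4-methylidene-5-oxooxolan-3-yl]-1-hydroxy-2-{[(2Z)-2-methylbut-2-enoyl]oxy}ethyl]-4-[(triethylsilyl)oxy]hepta-2,6-dienoate | C=C[C@H]1OC(=O)C(=C)[C@@H]1[C@H](OC(=O)/C(C)=C\C)[C@@H](O)/C(C(=O)OC)=C\[C@@H](O[Si](CC)(CC)CC)CC(=C)CO[Si](c2ccccc2)(c2ccccc2)C(C)(C)C | intermediate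
23 | methyl (2E,4S)-2-[(1S,2S)-1-(acetyloxy)-2-[(2R,3S)-2-ethenyl-4-methylidene-5-oxooxolan-3-yl]-2-{[(2Z)-2-methylbut-2-enoyl]oxy}ethyl]-6-{[(tert-butyldiphenylsilyl)oxy]methyl}-4-[(triethylsilyl)oxy]hepta-2,6-dienoate | C=C[C@H]1OC(=O)C(=C)[C@@H]1[C@H](OC(=O)/C(C)=C\C)[C@@H](OC(C)=O)/C(C(=O)OC)=C\[C@@H](O[Si](CC)(CC)CC)CC(=C)CO[Si](c2ccccc2)(c2ccccc2)C(C)(C)C | intermediate
24 | methyl (2E,4S)-2-[(1S,2S)-1-(acetyloxy)-2-[(2R,3S)-2-ethenyl-4-methylidene-5-oxooxolan-3-yl]-2-{[(2Z)-2-methylbut-2-enoyl]oxy}ethyl]-4-hydroxy-6-(hydroxymethyl)hepta-2,6-dienoate | C=C[C@H]1OC(=O)C(=C)[C@@H]1[C@H](OC(=O)/C(C)=C\C)[C@@H](OC(C)=O)/C(C(=O)OC)=C\[C@@H](O)CC(=C)CO | intermediate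
25 | methyl (3aS,4S,5S,6E,8S,10E,11aR)-5-(acetyloxy)-8-hydroxy-10-(hydroxymethyl)-3-methylidene-4-{[(2Z)-2-methylbut-2-enoyl]oxy}-2-oxo-2,3,3a,4,5,8,9,11a-octahydrocyclodeca[b]furan-6-carboxylate | C=C1C(=O)O[C@@H]2/C=C(/CO)C[C@H](O)/C=C(/C(=O)OC)[C@H](OC(C)=O)[C@@H](OC(=O)/C(C)=C\C)[C@@H]12 | target

**Step count and risks**

Total: 13 steps. Longest linear sequence: 11 steps (steps 1–6 and 9–13); the boronate 19 is a two-step side branch (steps 7–8).

Three steps most likely to fail: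

1. Step 9 (the proposed new step). The risks are a racemic background allylboration of the very electrophilic aldehyde, cyclisation and aromatisation of the γ-oxy enone back to a furan before the ketone is reduced, and modest Felkin selectivity at C9. The fallback uses known chemistry, sets out from 16 and returns at 21: a titanium–BINOL (Keck-type) allylation with an allylstannane. Alcohol 18 is converted with MsCl/Et3N into 2-{[(tert-butyldiphenylsilyl)oxy]methyl}prop-2-en-1-yl methanesulfonate F2 and then with Bu3SnLi (THF, −78 °C) into tributyl(2-{[(tert-butyldiphenylsilyl)oxy]methyl}prop-2-en-1-yl)stannane F3. Keto-enal 16 and F3 with the catalyst from Ti(OiPr)4 and (S)-BINOL (10 mol%, 4 Å MS, CH2Cl2, −20 °C, KF work-up) give the C2-hydroxy C9-ketone F4. This is reduced at once (NaBH4, CeCl3·7H2O, MeOH, −78 °C) to 21.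

2. Step 13. Closing a ten-membered ring onto a 1,1-disubstituted alkene that carries a hydroxymethyl group may stall or dimerise. The fallback sets out from 16 and returns at 25: it removes the oxygenated substituent from the metathesis partner and installs the C15 hydroxyl afterwards by allylic C–H oxidation. Keto-enal 16 is allylborated with commercial 2-methylallylboronic acid pinacol ester under the step 9 conditions (or via the stannane route above) to the boronate ester ketone F5, reduced in the same pot to the C4-methyl diol F6. As in steps 10 and 11 this gives the C2 triethylsilyl ether F7 and the C9 acetate F8. Metathesis of F8 (second-generation Hoveyda–Grubbs catalyst RuCl2(SIMes)(=CH-C6H4-2-OiPr), toluene, 80 °C) gives the 4-methyl macrocycle F9. Riley oxidation (SeO2, t-BuOOH, CH2Cl2, 23 °C) hydroxylates the methyl group, giving the CH2OH trans to C6 in the C2-silylated allylic alcohol F10. HF·pyridine then gives 25.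

3. Step 3. The Grignard addition may give a poor Felkin ratio at C6. The fallback sets out from 5 and returns at 8: it replaces kinetic control by thermodynamic control. The crude lactone mixture containing the C6 epimer, methyl 2-{(S)-[(2S,3S)-2-ethenyl-5-oxooxolan-3-yl][(triethylsilyl)oxy]methyl}furan-3-carboxylate F1 (cis-lactone), is treated with Pd(PPh3)4 (5 mol%) in THF at 50 °C. Reversible ionisation of the allylic lactone C6–O bond to the π-allylpalladium carboxylate and re-closure funnels F1 into the more stable trans-lactone 8.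

Further compounds
F1 | step 3 | methyl 2-{(S)-[(2S,3S)-2-ethenyl-5-oxooxolan-3-yl][(triethylsilyl)oxy]methyl}furan-3-carboxylate | C=C[C@@H]1OC(=O)C[C@@H]1[C@H](O[Si](CC)(CC)CC)c1occc1C(=O)OC
F2 | step 9 | 2-{[(tert-butyldiphenylsilyl)oxy]methyl}prop-2-en-1-yl methanesulfonate | C=C(COS(C)(=O)=O)CO[Si](c1ccccc1)(c1ccccc1)C(C)(C)C
F3 | step 9 | tributyl(2-{[(tert-butyldiphenylsilyl)oxy]methyl}prop-2-en-1-yl)stannane | C=C(C[Sn](CCCC)(CCCC)CCCC)CO[Si](c1ccccc1)(c1ccccc1)C(C)(C)C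
F4 | step 9 | methyl (2E,4S)-6-{[(tert-butyldiphenylsilyl)oxy]methyl}-2-[(2S)-2-[(2R,3S)-2-ethenyl-4-methylidene-5-oxooxolan-3-yl]-2-{[(2Z)-2-methylbut-2-enoyl]oxy}acetyl]-4-hydroxyhepta-2,6-dienoate | C=C[C@H]1OC(=O)C(=C)[C@@H]1[C@H](OC(=O)/C(C)=C\C)C(=O)/C(C(=O)OC)=C\[C@@H](O)CC(=C)CO[Si](c2ccccc2)(c2ccccc2)C(C)(C)C
F5 | step 13 | methyl (2E,4S)-2-[(2S)-2-[(2R,3S)-2-ethenyl-4-methylidene-5-oxooxolan-3-yl]-2-{[(2Z)-2-methylbut-2-enoyl]oxy}acetyl]-6-methyl-4-[(4,4,5,5-tetramethyl-1,3,2-dioxaborolan-2-yl)oxy]hepta-2,6-dienoate | C=C[C@H]1OC(=O)C(=C)[C@@H]1[C@H](OC(=O)/C(C)=C\C)C(=O)/C(C(=O)OC)=C\[C@@H](OB2OC(C)(C)C(C)(C)O2)CC(C)=C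
F6 | step 13 | methyl (2E,4S)-2-[(1S,2S)-2-[(2R,3S)-2-ethenyl-4-methylidene-5-oxooxolan-3-yl]-1-hydroxy-2-{[(2Z)-2-methylbut-2-enoyl]oxy}ethyl]-4-hydroxy-6-methylhepta-2,6-dienoate | C=C[C@H]1OC(=O)C(=C)[C@@H]1[C@H](OC(=O)/C(C)=C\C)[C@@H](O)/C(C(=O)OC)=C\[C@@H](O)CC(C)=C
F7 | step 13 | methyl (2E,4S)-2-[(1S,2S)-2-[(2R,3S)-2-ethenyl-4-methylidene-5-oxooxolan-3-yl]-1-hydroxy-2-{[(2Z)-2-methylbut-2-enoyl]oxy}ethyl]-6-methyl-4-[(triethylsilyl)oxy]hepta-2,6-dienoate | C=C[C@H]1OC(=O)C(=C)[C@@H]1[C@H](OC(=O)/C(C)=C\C)[C@@H](O)/C(C(=O)OC)=C\[C@@H](O[Si](CC)(CC)CC)CC(C)=C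
F8 | step 13 | methyl (2E,4S)-2-[(1S,2S)-1-(acetyloxy)-2-[(2R,3S)-2-ethenyl-4-methylidene-5-oxooxolan-3-yl]-2-{[(2Z)-2-methylbut-2-enoyl]oxy}ethyl]-6-methyl-4-[(triethylsilyl)oxy]hepta-2,6-dienoate | C=C[C@H]1OC(=O)C(=C)[C@@H]1[C@H](OC(=O)/C(C)=C\C)[C@@H](OC(C)=O)/C(C(=O)OC)=C\[C@@H](O[Si](CC)(CC)CC)CC(C)=C
F9 | step 13 | methyl (3aS,4S,5S,6E,8S,10Z,11aR)-5-(acetyloxy)-10-methyl-3-methylidene-4-{[(2Z)-2-methylbut-2-enoyl]oxy}-2-oxo-8-[(triethylsilyl)oxy]-2,3,3a,4,5,8,9,11a-octahydrocyclodeca[b]furan-6-carboxylate | C=C1C(=O)O[C@@H]2/C=C(/C)C[C@H](O[Si](CC)(CC)CC)/C=C(/C(=O)OC)[C@H](OC(C)=O)[C@@H](OC(=O)/C(C)=C\C)[C@@H]12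
F10 | step 13 | methyl (3aS,4S,5S,6E,8S,10E,11aR)-5-(acetyloxy)-10-(hydroxymethyl)-3-methylidene-4-{[(2Z)-2-methylbut-2-enoyl]oxy}-2-oxo-8-[(triethylsilyl)oxy]-2,3,3a,4,5,8,9,11a-octahydrocyclodeca[b]furan-6-carboxylate | C=C1C(=O)O[C@@H]2/C=C(/CO)C[C@H](O[Si](CC)(CC)CC)/C=C(/C(=O)OC)[C@H](OC(C)=O)[C@@H](OC(=O)/C(C)=C\C)[C@@H]12
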